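Numbering: C1 is the lactone carbonyl, C2 the acyloxy carbon, then C3, C4, Z-C5=C6, the carbinols C7 and C8, and C9, which carries the ring oxygen and the propyl chain C10–C12. The side chain is C1'–C6'.
Cuts, in retrosynthetic order: the O2–C1' ester (epoxyhexenoyl side chain), the C6–C7 ring bond, then the O9–C1 ester. The last cut is read as opening of a trans-2,3-epoxy alcohol at its propyl-bearing carbon by the C1 carboxylic acid.
Enabling feature: in the ten-membered ring (ring oxygen plus C1–C9), C7 is a carbinol allylic to the Z-C5=C6 alkene and adjacent to the oxygenated stereocentre C8. The C6–C7 bond can therefore come from a Z-alkenyl metal at C6 and a C7 aldehyde whose faces C8 differentiates.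
Forward order: the C1–C6 acid and the C7–C12 epoxy alcohol are joined at O9–C1, the lactone ring then closes at C6–C7, the preformed epoxy acid is attached at O2, and both silyl ethers are removed last.
Stereochemistry: C2 comes from (S)-trityl glycidyl ether. C8 (retained) and C9 (inverted) come from Sharpless epoxidation of (E)-hex-2-en-1-ol, and C7 from Felkin–Anh addition during ring closure. C4'/C5' come from Sharpless epoxidation of crotyl alcohol, the Z alkene from diimide reduction of an iodoalkyne, and the E enoate from a stabilised Wittig reagent.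

Key step: step 11

Remark: no bond at C8 or at the epoxide carbons is broken after they are set. The changes of descriptor along the route (C8 in 16, 19, 20 and 27; C2 of 23) arise only from altered CIP ranking of neighbouring groups.

Step 1
Reactants: 1 (S)-trityl glycidyl ether; 2 1-(trimethylsilyl)propyne
Product: 4 (2S)-6-(trimethylsilyl)-1-(trityloxy)hex-5-yn-2-ol, via lithiated silylpropyne 3 (not isolated)
Conditions: 2, n-BuLi, TMEDA, THF, −20 °C; then 1, −78 °C → rt; H2O
Reagents that add atoms: none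
Why: Propargylic lithiation of the silylpropyne followed by SN2 opening of the terminal epoxide at its CH2 carbon is a standard homopropargylic alcohol synthesis; the silyl group blocks the alkyne terminus and directs the ambident anion to react at its propargylic carbon, and the C2 stereocentre takes no part.

Step 2
Reactants: 4 (2S)-6-(trimethylsilyl)-1-(trityloxy)hex-5-yn-2-ol
Product: 5 (2S)-2-(4-methoxybenzyloxy)-6-(trimethylsilyl)-1-(trityloxy)hex-5-yne
Conditions: NaH, PMBCl, Bu4NI (cat.), THF/DMF, 0 °C → rt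
Reagents that add atoms: 4-methoxybenzyl chloride COc1ccc(CCl)cc1
Why: Williamson etherification of the secondary alkoxide leaves the base-stable trityl ether untouched, and any adventitious loss of the alkynyl silyl group is harmless because step 3 iodinates the alkyne terminus in either form.

Step 3
Reactants: 5 (2S)-2-(4-methoxybenzyloxy)-6-(trimethylsilyl)-1-(trityloxy)hex-5-yne
Product: 6 (2S)-6-iodo-2-(4-methoxybenzyloxy)-1-(trityloxy)hex-5-yne
Conditions: NIS, AgNO3 (cat.), acetone, rt, dark
Reagents that add atoms: N-iodosuccinimide O=C1CCC(=O)N1I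
Why: Silver-catalysed iododesilylation of an alkynylsilane with N-iodosuccinimide is a known direct route to 1-iodoalkynes; it saves a separate desilylation and runs under near-neutral conditions that the trityl and PMB ethers tolerate.

Step 4
Reactants: 6 (2S)-6-iodo-2-(4-methoxybenzyloxy)-1-(trityloxy)hex-5-yne
Product: 7 (2S,5Z)-6-iodo-2-(4-methoxybenzyloxy)-1-(trityloxy)hex-5-ene
Conditions: 2-nitrobenzenesulfonylhydrazide, Et3N, THF/i-PrOH, rt
Reagents that add atoms: none
Why: Diimide released from the sulfonylhydrazide transfers both hydrogens to one face of the iodoalkyne in a concerted syn addition, the standard route to Z-1-iodoalkenes; it leaves the carbon–iodine bond and both ethers intact, and stopping at consumption of 6 limits over-reduction.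

Step 5
Reactants: 7 (2S,5Z)-6-iodo-2-(4-methoxybenzyloxy)-1-(trityloxy)hex-5-ene
Product: 8 (2S,5Z)-6-iodo-2-(4-methoxybenzyloxy)hex-5-en-1-ol
Conditions: TsOH·H2O (cat.), MeOH/CH2Cl2, 0 °C → rt
Reagents that add atoms: none
Why: Acid-catalysed methanolysis of the trityl ether (SN1 through the trityl cation) is much faster than cleavage of the PMB ether, so only the primary C1 alcohol is released.

Step 6
Reactants: 8 (2S,5Z)-6-iodo-2-(4-methoxybenzyloxy)hex-5-en-1-ol
Product: 10 (2S,5Z)-6-iodo-2-(4-methoxybenzyloxy)hex-5-enoic acid, via aldehyde 9 (not isolated)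
Conditions: TEMPO (cat.), PhI(OAc)2, MeCN/H2O, rt
Reagents that add atoms: water O
Why: Oxoammonium-mediated oxidation in aqueous acetonitrile takes the primary alcohol through 9 and its hydrate to the acid in one flask under near-neutral conditions that spare the PMB ether, the iodoalkene and the alpha stereocentre.

Step 7
Reactants: 11 (E)-hex-2-en-1-ol
Product: 12 [(2S,3S)-3-propyloxiran-2-yl]methanol
Conditions: Ti(OiPr)4 (cat.), L-(+)-diethyl tartrate (cat.), t-BuOOH, 4 Å MS, CH2Cl2, −20 °C
Reagents that add atoms: tert-butyl hydroperoxide CC(C)(C)OO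
Why: In the catalytic Sharpless asymmetric epoxidation the L-(+)-tartrate ligand delivers oxygen to the face of the E-allylic alcohol that gives the (2S,3S)-epoxide, which fixes the future C8 and, before its inversion, C9.

Step 8
Reactants: 10 (2S,5Z)-6-iodo-2-(4-methoxybenzyloxy)hex-5-enoic acid; 12 [(2S,3S)-3-propyloxiran-2-yl]methanol
Product: 13 (2S,3R)-1,2-dihydroxyhexan-3-yl (2S,5Z)-6-iodo-2-(4-methoxybenzyloxy)hex-5-enoate
Conditions: Ti(OiPr)4 (1.5 equiv), 12 in slight excess over 10, CH2Cl2, 0 °C → rt; cold aq. tartaric acid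
Reagents that add atoms: none
Why: In the Ti(OiPr)4-mediated opening of a 2,3-epoxy alcohol by a carboxylic acid the substrate binds titanium through its alkoxide and oxirane oxygens, so the carboxylate attacks the propyl-bearing carbon in SN2 fashion with inversion (C9 becomes R) while the C8–O bond is kept, which gives the 8,9-anti pair; the diol is carried on at once to outrun acyl migration.

Step 9
Reactants: 13 (2S,3R)-1,2-dihydroxyhexan-3-yl (2S,5Z)-6-iodo-2-(4-methoxybenzyloxy)hex-5-enoate
Product: 14 (2S,3R)-1,2-bis(triethylsilyloxy)hexan-3-yl (2S,5Z)-6-iodo-2-(4-methoxybenzyloxy)hex-5-enoate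
Conditions: TESOTf, 2,6-lutidine, CH2Cl2, −78 °C
Reagents that add atoms: triethylsilyl triflate CC[Si](CC)(CC)OS(=O)(=O)C(F)(F)F
Why: Silylation with the silyl triflate and a hindered pyridine base is complete within minutes at −78 °C, too cold and too brief for the acyl group to shift from O9 to O8 or O7.

Step 10
Reactants: 14 (2S,3R)-1,2-bis(triethylsilyloxy)hexan-3-yl (2S,5Z)-6-iodo-2-(4-methoxybenzyloxy)hex-5-enoate
Product: 16 (2R,3R)-1-oxo-2-(triethylsilyloxy)hexan-3-yl (2S,5Z)-6-iodo-2-(4-methoxybenzyloxy)hex-5-enoate, via alkoxysulfonium chloride 15 (not isolated)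
Conditions: (COCl)2, DMSO, CH2Cl2, −78 → −40 °C; Et3N, −78 °C; cold pH 7 buffer; used crude
Reagents that add atoms: none
Why: In the Swern oxidation applied directly to a primary triethylsilyl ether the chlorosulfonium salt exchanges only the unhindered primary silyl group to give 15, which collapses to the aldehyde when the amine is added while the secondary C8 ether survives; the cold buffered quench limits E1cB loss of the C9 carboxylate and epimerisation at C8.

Step 11
Reactants: 16 (2R,3R)-1-oxo-2-(triethylsilyloxy)hexan-3-yl (2S,5Z)-6-iodo-2-(4-methoxybenzyloxy)hex-5-enoate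
Product: 18 (2S,5Z,7S,8S,9R)-7-hydroxy-2-(4-methoxybenzyloxy)-8-(triethylsilyloxy)dodec-5-en-9-olide, via Z-alkenylchromium dichloride 17 (not isolated)
Conditions: CrCl2 (excess), NiCl2 (cat.), degassed DMF, rt, slow addition of 16 to high dilution; aq. work-up
Reagents that add atoms: none
Why: CrCl2 reduces NiCl2 to zerovalent nickel, which inserts into the C6 carbon–iodine bond with retention; transmetalation to trivalent chromium gives 17, whose non-basic carbon–chromium bond adds 1,2 to the C7 aldehyde, and aqueous work-up frees the C7 hydroxyl. The closest known reaction type is the intramolecular Nozaki–Hiyama–Kishi reaction of iodoalkenyl aldehydes, established for medium-ring and macrocyclic lactone allylic alcohols, ten-membered lactones included. The ten-membered ring (ring oxygen plus C1–C9) closes in the 10-exo-trig mode by C6–C7 bond formation, the carbonyl oxygen staying outside the ring. C7, the only new stereocentre, is controlled by C8: the bulky, non-chelating OTES group lies antiperiplanar to the incoming carbon (polar Felkin–Anh model), which leads to the 7,8-anti, 7S carbinol. The step needs chemoselectivity for the aldehyde over the C1 ester (organochromium reagents ignore esters and neither enolise nor eliminate the beta-acyloxy aldehyde), cyclisation over oligomerisation (slow addition to high dilution, with the cis alkene and the planar ester folding the chain), and retention of the Z geometry. Geometry is the delicate point, because cis-disubstituted alkenylchromium species can drift towards trans; a low nickel loading, fast intramolecular capture of 17 and the lower strain of a cis- relative to a trans-cyclodecene-type ring should hold the Z alkene.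

Step 12
Reactants: 18 (2S,5Z,7S,8S,9R)-7-hydroxy-2-(4-methoxybenzyloxy)-8-(triethylsilyloxy)dodec-5-en-9-olide
Product: 19 (2S,5Z,7S,8R,9R)-2-(4-methoxybenzyloxy)-7,8-bis(triethylsilyloxy)dodec-5-en-9-olide
Conditions: TESOTf, 2,6-lutidine, CH2Cl2, −78 °C
Reagents that add atoms: triethylsilyl triflate CC[Si](CC)(CC)OS(=O)(=O)C(F)(F)F
Why: Routine silylation of the allylic C7 alcohol masks it, so that O2 will be the only free hydroxyl after the next step, and it touches no stereocentre.

Step 13
Reactants: 19 (2S,5Z,7S,8R,9R)-2-(4-methoxybenzyloxy)-7,8-bis(triethylsilyloxy)dodec-5-en-9-olide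
Product: 20 (2S,5Z,7S,8R,9R)-2-hydroxy-7,8-bis(triethylsilyloxy)dodec-5-en-9-olide
Conditions: DDQ, CH2Cl2/pH 7 buffer, 0 °C
Reagents that add atoms: none
Why: Oxidative PMB cleavage with DDQ (hydride abstraction at the electron-rich benzylic position, then hydrolysis) is orthogonal to the silyl ethers, the lactone and the isolated Z alkene, and the buffer neutralises the acidic hydroquinone that could otherwise strip the TES groups.

Step 14
Reactants: 21 (E)-but-2-en-1-ol
Product: 22 [(2S,3S)-3-methyloxiran-2-yl]methanol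
Conditions: Ti(OiPr)4 (cat.), L-(+)-diethyl tartrate (cat.), anhydrous t-BuOOH, 4 Å MS, CH2Cl2, −20 °C; non-aqueous work-up, distillation
Reagents that add atoms: tert-butyl hydroperoxide CC(C)(C)OO
Why: The Sharpless asymmetric epoxidation with the L-(+)-tartrate ligand sets both oxirane carbons as (2S,3S), as in step 7, and the non-aqueous isolation avoids loss of the small, water-soluble product.

Step 15
Reactants: 22 [(2S,3S)-3-methyloxiran-2-yl]methanol
Product: 24 methyl (2E,4S,5S)-4,5-epoxyhex-2-enoate, via epoxy aldehyde 23 (not isolated)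
Conditions: TEMPO (cat.), PhI(OAc)2, CH2Cl2, rt; then Ph3P=CHCO2Me, rt
Reagents that add atoms: methyl (triphenylphosphoranylidene)acetate COC(=O)C=P(c1ccccc1)(c1ccccc1)c1ccccc1
Why: The one-pot oxoammonium oxidation and Wittig olefination avoids isolating the volatile, epimerisable 23; the stabilised ylide is inherently E-selective in an aprotic solvent, and the oxirane carbons are not involved.

Step 16
Reactants: 24 methyl (2E,4S,5S)-4,5-epoxyhex-2-enoate
Product: 25 (2E,4S,5S)-4,5-epoxyhex-2-enoic acid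
Conditions: LiOH, THF/H2O, 0 °C; aq. NaHSO4 to pH 4, 0 °C; used without storage
Reagents that add atoms: lithium hydroxide [Li+].[OH-]
Why: Saponification of the methyl ester at 0 °C is faster than conjugate addition or oxirane opening, and acidifying only to pH 4 in the cold keeps the vinyl epoxide closed.

Step 17
Reactants: 20 (2S,5Z,7S,8R,9R)-2-hydroxy-7,8-bis(triethylsilyloxy)dodec-5-en-9-olide; 25 (2E,4S,5S)-4,5-epoxyhex-2-enoic acid
Product: 27 (2S,5Z,7S,8R,9R)-2-[(2E,4S,5S)-4,5-epoxyhex-2-enoyloxy]-7,8-bis(triethylsilyloxy)dodec-5-en-9-olide, via O-acylisourea 26 (not isolated)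
Conditions: DCC, DMAP (cat.), CH2Cl2, 0 °C
Reagents that add atoms: none
Why: In the Steglich esterification DMAP-catalysed acyl transfer from 26 acylates the only free hydroxyl (O2) with retention at C2, and the low temperature and sub-stoichiometric base guard against C2 epimerisation and gamma-deprotonation of the epoxy enoate.

Step 18
Reactants: 27 (2S,5Z,7S,8R,9R)-2-[(2E,4S,5S)-4,5-epoxyhex-2-enoyloxy]-7,8-bis(triethylsilyloxy)dodec-5-en-9-olide
Product: 28 (2S,5Z,7S,8S,9R)-2-[(2E,4S,5S)-4,5-epoxyhex-2-enoyloxy]-7,8-dihydroxydodec-5-en-9-olide (CNP0590330.3)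
Conditions: HF·pyridine, pyridine, THF, 0 °C
Reagents that add atoms: none
Why: Fluoride-driven cleavage of the two secondary TES ethers is fast at 0 °C, and the pyridine-buffered medium is neither acidic enough to open the electron-poor vinyl epoxide nor basic enough to cause acyl migration or lactone opening.

Compound list
1 | (S)-trityl glycidyl ether, (2S)-2-(trityloxymethyl)oxirane | C(OC(c1ccccc1)(c1ccccc1)c1ccccc1)[C@@H]2CO2 | starting material
2 | 1-(trimethylsilyl)propyne | CC#C[Si](C)(C)C | starting material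
3 | 3-lithio-1-(trimethylsilyl)propyne | [Li]CC#C[Si](C)(C)C | intermediate
4 | (2S)-6-(trimethylsilyl)-1-(trityloxy)hex-5-yn-2-ol | C(OC(c1ccccc1)(c1ccccc1)c1ccccc1)[C@@H](O)CCC#C[Si](C)(C)C | intermediate
5 | (2S)-2-(4-methoxybenzyloxy)-6-(trimethylsilyl)-1-(trityloxy)hex-5-yne | C(OC(c1ccccc1)(c1ccccc1)c1ccccc1)[C@@H](OCc1ccc(OC)cc1)CCC#C[Si](C)(C)C | intermediate
6 | (2S)-6-iodo-2-(4-methoxybenzyloxy)-1-(trityloxy)hex-5-yne | C(OC(c1ccccc1)(c1ccccc1)c1ccccc1)[C@@H](OCc1ccc(OC)cc1)CCC#CI | intermediate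
7 | (2S,5Z)-6-iodo-2-(4-methoxybenzyloxy)-1-(trityloxy)hex-5-ene | C(OC(c1ccccc1)(c1ccccc1)c1ccccc1)[C@@H](OCc1ccc(OC)cc1)CC/C=C\I | intermediate
8 | (2S,5Z)-6-iodo-2-(4-methoxybenzyloxy)hex-5-en-1-ol | OC[C@@H](OCc1ccc(OC)cc1)CC/C=C\I | intermediate
9 | (2S,5Z)-6-iodo-2-(4-methoxybenzyloxy)hex-5-enal | O=C[C@@H](OCc1ccc(OC)cc1)CC/C=C\I | intermediate
10 | (2S,5Z)-6-iodo-2-(4-methoxybenzyloxy)hex-5-enoic acid (C1–C6 acid fragment) | OC(=O)[C@@H](OCc1ccc(OC)cc1)CC/C=C\I | intermediate
11 | (E)-hex-2-en-1-ol | CCC/C=C/CO | starting material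
12 | [(2S,3S)-3-propyloxiran-2-yl]methanol | OC[C@@H]1O[C@H]1CCC | intermediate
13 | (2S,3R)-1,2-dihydroxyhexan-3-yl (2S,5Z)-6-iodo-2-(4-methoxybenzyloxy)hex-5-enoate | CCC[C@@H](OC(=O)[C@@H](OCc1ccc(OC)cc1)CC/C=C\I)[C@@H](O)CO | intermediate
14 | (2S,3R)-1,2-bis(triethylsilyloxy)hexan-3-yl (2S,5Z)-6-iodo-2-(4-methoxybenzyloxy)hex-5-enoate | CCC[C@@H](OC(=O)[C@@H](OCc1ccc(OC)cc1)CC/C=C\I)[C@@H](O[Si](CC)(CC)CC)CO[Si](CC)(CC)CC | intermediate
15 | dimethyl(alkoxy)sulfonium chloride at O7 of the C8-OTES ester | CCC[C@@H](OC(=O)[C@@H](OCc1ccc(OC)cc1)CC/C=C\I)[C@@H](O[Si](CC)(CC)CC)CO[S+](C)C.[Cl-] | intermediate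
16 | (2R,3R)-1-oxo-2-(triethylsilyloxy)hexan-3-yl (2S,5Z)-6-iodo-2-(4-methoxybenzyloxy)hex-5-enoate (cyclisation precursor) | CCC[C@@H](OC(=O)[C@@H](OCc1ccc(OC)cc1)CC/C=C\I)[C@@H](O[Si](CC)(CC)CC)C=O | intermediate
17 | Z-alkenylchromium dichloride derived from 16 (CrCl2 unit on C6) | CCC[C@@H](OC(=O)[C@@H](OCc1ccc(OC)cc1)CC/C=C\[Cr](Cl)Cl)[C@@H](O[Si](CC)(CC)CC)C=O | intermediate
18 | (2S,5Z,7S,8S,9R)-7-hydroxy-2-(4-methoxybenzyloxy)-8-(triethylsilyloxy)dodec-5-en-9-olide | CCC[C@H]1OC(=O)[C@@H](OCc2ccc(OC)cc2)CC/C=C\[C@H](O)[C@@H]1O[Si](CC)(CC)CC | intermediate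
19 | (2S,5Z,7S,8R,9R)-2-(4-methoxybenzyloxy)-7,8-bis(triethylsilyloxy)dodec-5-en-9-olide | CCC[C@H]1OC(=O)[C@@H](OCc2ccc(OC)cc2)CC/C=C\[C@H](O[Si](CC)(CC)CC)[C@@H]1O[Si](CC)(CC)CC | intermediate
20 | (2S,5Z,7S,8R,9R)-2-hydroxy-7,8-bis(triethylsilyloxy)dodec-5-en-9-olide | CCC[C@H]1OC(=O)[C@@H](O)CC/C=C\[C@H](O[Si](CC)(CC)CC)[C@@H]1O[Si](CC)(CC)CC | intermediate
21 | (E)-but-2-en-1-ol (crotyl alcohol, E-enriched grade) | C/C=C/CO | starting material
22 | [(2S,3S)-3-methyloxiran-2-yl]methanol | OC[C@@H]1O[C@H]1C | intermediate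
23 | (2R,3S)-3-methyloxirane-2-carbaldehyde | O=C[C@@H]1O[C@H]1C | intermediate
24 | methyl (2E,4S,5S)-4,5-epoxyhex-2-enoate | COC(=O)/C=C/[C@@H]1O[C@H]1C | intermediate
25 | (2E,4S,5S)-4,5-epoxyhex-2-enoic acid | OC(=O)/C=C/[C@@H]1O[C@H]1C | intermediate
26 | N,N'-dicyclohexyl-O-[(2E,4S,5S)-4,5-epoxyhex-2-enoyl]isourea | C1CCCCC1N=C(NC2CCCCC2)OC(=O)/C=C/[C@@H]3O[C@H]3C | intermediate
27 | (2S,5Z,7S,8R,9R)-2-[(2E,4S,5S)-4,5-epoxyhex-2-enoyloxy]-7,8-bis(triethylsilyloxy)dodec-5-en-9-olide | CCC[C@H]1OC(=O)[C@@H](OC(=O)/C=C/[C@@H]2O[C@H]2C)CC/C=C\[C@H](O[Si](CC)(CC)CC)[C@@H]1O[Si](CC)(CC)CC | intermediate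
28 | (2S,5Z,7S,8S,9R)-2-[(2E,4S,5S)-4,5-epoxyhex-2-enoyloxy]-7,8-dihydroxydodec-5-en-9-olide (CNP0590330.3) | CCC[C@H]1OC(=O)[C@@H](OC(=O)/C=C/[C@@H]2O[C@H]2C)CC/C=C\[C@H](O)[C@@H]1O | target

Total step count: 18
Longest linear sequence: 14 steps from 1 (steps 1–6, 8–13, 17 and 18)

Steps most likely to fail

**Step 11 (ring closure).** The alkenyl-metal intermediate may lose its cis geometry before the aldehyde captures it, so that trans or mixed ring alkenes result.
- The fallback sets out from 6 and comes back at 18. It installs the alkene only after the ring exists.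
- Iodoalkyne 6 skips the diimide reduction and is detritylated (TsOH, MeOH) to (2S)-6-iodo-2-(4-methoxybenzyloxy)hex-5-yn-1-ol F1.
- TEMPO/PhI(OAc)2 in aqueous MeCN oxidises F1 through (2S)-6-iodo-2-(4-methoxybenzyloxy)hex-5-ynal F2 to (2S)-6-iodo-2-(4-methoxybenzyloxy)hex-5-ynoic acid F3.
- Ti(OiPr)4-mediated opening of 12 by F3 gives the iodoalkynyl diol ester F4, and TESOTf/2,6-lutidine gives the iodoalkynyl bis(triethylsilyl) ether F5.
- Swern oxidation, through the iodoalkynyl alkoxysulfonium chloride F6, gives the iodoalkynyl aldehyde F7.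
- CrCl2 with catalytic NiCl2 converts F7 into the alkynylchromium dichloride F8, which closes the ring to the ten-membered cyclic propargylic alcohol F9. This is the alkynyl variant of the same chromium chemistry, known for ten-membered cycloalkynes.
- Semi-hydrogenation (H2, Pd on CaCO3 poisoned with Pb(OAc)2, quinoline) then gives 18. Syn delivery of hydrogen to the ring alkyne allows only the Z alkene.

**Step 8 (fragment union).** The acyl group may migrate from O9 to O8 or O7 in the titanium medium or on work-up. Isopropoxide may compete as nucleophile, or the valuable acid may be consumed unproductively.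
- The fallback sets out from 12 and comes back at 14. The union becomes an acylation of a preformed, fully protected C9 alcohol.
- Benzoic acid opens 12 under Ti(OiPr)4 to (2S,3R)-1,2-dihydroxyhexan-3-yl benzoate F10.
- TESOTf/2,6-lutidine gives (2S,3R)-1,2-bis(triethylsilyloxy)hexan-3-yl benzoate F11.
- i-Bu2AlH at −78 °C removes the benzoate reductively to give (2S,3R)-1,2-bis(triethylsilyloxy)hexan-3-ol F12.
- Acid 10 is activated with DCC as the O-acylisourea of acid 10 F13 and, with catalytic DMAP, acylates F12 with retention at C9 to give 14.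

**Step 10 (aldehyde formation).** Exposure of the nascent beta-acyloxy aldehyde to triethylamine may cause E1cB loss of the C9 carboxylate or epimerisation at C8. The primary and secondary silyl ethers may also be discriminated incompletely.
- The fallback sets out from 14 and comes back at 16. It separates deprotection from oxidation and uses no amine.
- Selective methanolysis of the primary silyl ether (PPTS, MeOH/CH2Cl2, −10 °C) gives the C7 primary alcohol F14.
- F14 is oxidised at once with Dess–Martin periodinane buffered by solid NaHCO3 in CH2Cl2 at 0 °C, and the resulting 16 is taken straight into step 11.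

Further compounds
F1 | step 11 | (2S)-6-iodo-2-(4-methoxybenzyloxy)hex-5-yn-1-ol | OC[C@@H](OCc1ccc(OC)cc1)CCC#CI
F2 | step 11 | (2S)-6-iodo-2-(4-methoxybenzyloxy)hex-5-ynal | O=C[C@@H](OCc1ccc(OC)cc1)CCC#CI
F3 | step 11 | (2S)-6-iodo-2-(4-methoxybenzyloxy)hex-5-ynoic acid | OC(=O)[C@@H](OCc1ccc(OC)cc1)CCC#CI
F4 | step 11 | (2S,3R)-1,2-dihydroxyhexan-3-yl (2S)-6-iodo-2-(4-methoxybenzyloxy)hex-5-ynoate | CCC[C@@H](OC(=O)[C@@H](OCc1ccc(OC)cc1)CCC#CI)[C@@H](O)CO
F5 | step 11 | (2S,3R)-1,2-bis(triethylsilyloxy)hexan-3-yl (2S)-6-iodo-2-(4-methoxybenzyloxy)hex-5-ynoate | CCC[C@@H](OC(=O)[C@@H](OCc1ccc(OC)cc1)CCC#CI)[C@@H](O[Si](CC)(CC)CC)CO[Si](CC)(CC)CC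
F6 | step 11 | dimethyl(alkoxy)sulfonium chloride at O7 of the iodoalkynyl C8-OTES ester | CCC[C@@H](OC(=O)[C@@H](OCc1ccc(OC)cc1)CCC#CI)[C@@H](O[Si](CC)(CC)CC)CO[S+](C)C.[Cl-]
F7 | step 11 | (2R,3R)-1-oxo-2-(triethylsilyloxy)hexan-3-yl (2S)-6-iodo-2-(4-methoxybenzyloxy)hex-5-ynoate | CCC[C@@H](OC(=O)[C@@H](OCc1ccc(OC)cc1)CCC#CI)[C@@H](O[Si](CC)(CC)CC)C=O
F8 | step 11 | alkynylchromium dichloride derived from F7 (CrCl2 unit on C6) | CCC[C@@H](OC(=O)[C@@H](OCc1ccc(OC)cc1)CCC#C[Cr](Cl)Cl)[C@@H](O[Si](CC)(CC)CC)C=O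
F9 | step 11 | (2S,7S,8S,9R)-7-hydroxy-2-(4-methoxybenzyloxy)-8-(triethylsilyloxy)dodec-5-yn-9-olide | CCC[C@H]1OC(=O)[C@@H](OCc2ccc(OC)cc2)CCC#C[C@H](O)[C@@H]1O[Si](CC)(CC)CC
F10 | step 8 | (2S,3R)-1,2-dihydroxyhexan-3-yl benzoate | CCC[C@@H](OC(=O)c1ccccc1)[C@@H](O)CO
F11 | step 8 | (2S,3R)-1,2-bis(triethylsilyloxy)hexan-3-yl benzoate | CCC[C@@H](OC(=O)c1ccccc1)[C@@H](O[Si](CC)(CC)CC)CO[Si](CC)(CC)CC
F12 | step 8 | (2S,3R)-1,2-bis(triethylsilyloxy)hexan-3-ol | CCC[C@@H](O)[C@@H](O[Si](CC)(CC)CC)CO[Si](CC)(CC)CC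
F13 | step 8 | N,N'-dicyclohexyl-O-[(2S,5Z)-6-iodo-2-(4-methoxybenzyloxy)hex-5-enoyl]isourea | C1CCCCC1N=C(NC2CCCCC2)OC(=O)[C@@H](OCc3ccc(OC)cc3)CC/C=C\I
F14 | step 10 | (2S,3R)-1-hydroxy-2-(triethylsilyloxy)hexan-3-yl (2S,5Z)-6-iodo-2-(4-methoxybenzyloxy)hex-5-enoate | CCC[C@@H](OC(=O)[C@@H](OCc1ccc(OC)cc1)CC/C=C\I)[C@@H](O[Si](CC)(CC)CC)CO
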